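**Retrosynthetic overview**
- The plan rests on lactone carbon C19 of the ring O–C21(=O)–C20–C19–C18–C17: it bears three CH2 arms (C18, C20, C22), and C20–C21 and C22–C23 are the two halves of the C=C of a 4-substituted cyclopentene. Cleaving that alkene to a glutaric acid and letting the C17 hydroxyl lactonise under equilibration builds the ring and sets C19 from C17.
- Disconnections, late to early: C11–C12 (nickel-catalysed enyne–aldehyde reductive coupling of 25 with 45, then oxidation and CBS reduction for C11), C23=C24 (Horner–Wadsworth–Emmons), C12–C15 enyne (hydrozirconation–iodination, Sonogashira), C4–C5 (Suzuki–Miyaura).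
- Stereocentres: C16/C17 and C7/C8 by Evans syn aldols, C9 by Evans–Saksena anti reduction, C19 in the key lactonisation, C11 by CBS reduction.
- Rings: oxazole and cyclopentene are bought; the cyclopentene is cleaved and the δ-lactone is the only ring closed (step 8).

Key step: step 8

Remark: carbons are numbered C1 (oxazolyl CH=) to C21 (lactone C=O) and C22–C25 along the butenoic acid arm; the C17 hydroxyl enters the key step as its triethylsilyl ether and the alkyne as a terminal alkyne, and the syn C16/C17 pair is made by an auxiliary aldol plus alkyne homologation because open-transition-state allenylmetal additions are not reliably syn-selective with an α-unbranched aldehyde such as 3.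

**Route**

Step 1
Reactants: 1 2-(cyclopent-3-en-1-yl)acetic acid
Product: 2 2-(cyclopent-3-en-1-yl)ethan-1-ol
Conditions: LiAlH4, THF, 0 °C to rt
Reagents that add atoms: none
Why: Hydride reduction of a carboxylic acid with LiAlH4 gives the primary alcohol and leaves the isolated ring alkene untouched.

Step 2
Reactants: 2 2-(cyclopent-3-en-1-yl)ethan-1-ol
Product: 3 2-(cyclopent-3-en-1-yl)acetaldehyde
Conditions: Dess–Martin periodinane, NaHCO3, CH2Cl2, 0 °C to rt
Reagents that add atoms: none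
Why: Dess–Martin oxidation stops at the aldehyde under buffered non-aqueous conditions, and the volatile product would be used as a solution.

Step 3
Reactants: 3 2-(cyclopent-3-en-1-yl)acetaldehyde; 4 (4S)-4-benzyl-3-propanoyl-1,3-oxazolidin-2-one
Product: 6 (4S)-4-benzyl-3-[(2S,3R)-4-(cyclopent-3-en-1-yl)-3-hydroxy-2-methylbutanoyl]-1,3-oxazolidin-2-one, via Z-boron enolate 5 (not isolated)
Conditions: Bu2BOTf, Et3N, CH2Cl2, 0 °C; then 3, −78 to 0 °C; H2O2, MeOH, pH 7 buffer
Reagents that add atoms: none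
Why: Evans syn aldol, in which the Z boron enolate adds through a closed Zimmerman–Traxler chair on the face away from the benzyl group, so C16 and C17 (2S,3R in the adduct) should be set by the auxiliary even though 3 has no α-branch.

Step 4
Reactants: 6 (4S)-4-benzyl-3-[(2S,3R)-4-(cyclopent-3-en-1-yl)-3-hydroxy-2-methylbutanoyl]-1,3-oxazolidin-2-one
Product: 7 (2S,3R)-4-(cyclopent-3-en-1-yl)-3-hydroxy-N-methoxy-N,2-dimethylbutanamide
Conditions: MeNH(OMe)·HCl, AlMe3, CH2Cl2, −10 °C to rt; aq. potassium sodium tartrate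
Reagents that add atoms: N,O-dimethylhydroxylamine hydrochloride CNOC.Cl
Why: Weinreb transamination with the aluminium amide, assisted by the free β-hydroxyl, releases the auxiliary without epimerising C16.

Step 5
Reactants: 7 (2S,3R)-4-(cyclopent-3-en-1-yl)-3-hydroxy-N-methoxy-N,2-dimethylbutanamide
Product: 8 (2S,3R)-4-(cyclopent-3-en-1-yl)-N-methoxy-N,2-dimethyl-3-(triethylsilyloxy)butanamide
Conditions: Et3SiCl, imidazole, DMF, 0 °C to rt
Reagents that add atoms: chlorotriethylsilane CC[Si](Cl)(CC)CC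
Why: Silyl ether formation masks the C17 hydroxyl for the reduction and homologation, and the triethylsilyl group is labile enough to fall off in the acid stage of step 8.

Step 6
Reactants: 8 (2S,3R)-4-(cyclopent-3-en-1-yl)-N-methoxy-N,2-dimethyl-3-(triethylsilyloxy)butanamide
Product: 9 (2S,3R)-4-(cyclopent-3-en-1-yl)-2-methyl-3-(triethylsilyloxy)butanal
Conditions: i-Bu2AlH, THF, −78 °C; aq. potassium sodium tartrate
Reagents that add atoms: none
Why: Partial reduction of a Weinreb amide through its stable chelated tetrahedral intermediate gives the aldehyde without over-reduction or epimerisation at low temperature.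

Step 7
Reactants: 9 (2S,3R)-4-(cyclopent-3-en-1-yl)-2-methyl-3-(triethylsilyloxy)butanal
Product: 10 {[(2R,3R)-1-(cyclopent-3-en-1-yl)-3-methylpent-4-yn-2-yl]oxy}triethylsilane
Conditions: dimethyl (1-diazo-2-oxopropyl)phosphonate, K2CO3, MeOH, 0 °C to rt
Reagents that add atoms: dimethyl (1-diazo-2-oxopropyl)phosphonate CC(=O)C(=[N+]=[N-])P(=O)(OC)OC
Why: Ohira–Bestmann (Seyferth–Gilbert) homologation turns the aldehyde into the terminal alkyne under mild carbonate conditions that normally preserve an α-stereocentre.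

Step 8
Reactants: 10 {[(2R,3R)-1-(cyclopent-3-en-1-yl)-3-methylpent-4-yn-2-yl]oxy}triethylsilane
Product: 14 2-[(2R,4S)-2-[(2R)-but-3-yn-2-yl]-6-oxooxan-4-yl]acetic acid, via silyloxy dialdehyde 11 (not isolated), via silyloxy diacid 12 (not isolated), via hydroxy diacid 13 (not isolated)
Conditions: O3 (1 equiv, metered), MeCN–H2O 9:1, 0 °C; then NaClO2, NaH2PO4, H2O2, 0 °C to rt; then TsOH·H2O (cat.), PhMe, 80 °C
Reagents that add atoms: ozone O=[O+][O-]; water O; sodium chlorite [Na+].[O-]Cl=O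
Why: Ozone adds to the strained cis ring alkene by 1,3-dipolar cycloaddition, the primary ozonide fragments, water traps the carbonyl oxide, and chlorite oxidises dialdehyde 11 to the 3-substituted glutaric acid 12; acid then removes the silyl group and the C17 hydroxyl closes onto one carboxymethyl arm. The closest known reaction types are oxidative ozonolysis of cyclopentenes to glutaric acids and acid-catalysed δ-lactonisation of a 3-substituted glutaric acid by a pendant hydroxyl under equilibrating conditions. The ring O–C21–C20–C19–C18–C17 closes by 6-exo-trig addition–elimination at the carboxyl carbon, forming the O–C21 bond. C19 becomes a stereocentre only through the choice of arm and is controlled by C17: the two lactones interconvert through hydroxy diacid 13 or its cyclic anhydride, and the cis-4,6 isomer, with the butynyl group and the carboxymethyl arm both equatorial, should dominate at equilibrium. The step needs chemoselectivity for the ring alkene over the terminal alkyne, secured by the much faster ozone addition to a cis-disubstituted strained alkene and by metering one equivalent of ozone, and it needs arm selectivity, secured by the diequatorial preference, with the minor trans lactone separated and returned to the equilibration.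

Step 9
Reactants: 14 2-[(2R,4S)-2-[(2R)-but-3-yn-2-yl]-6-oxooxan-4-yl]acetic acid
Product: 16 (4R,6R)-6-[(2R)-but-3-yn-2-yl]-4-(2-hydroxyethyl)oxan-2-one, via mixed carbonic anhydride 15 (not isolated)
Conditions: i-BuOCOCl, N-methylmorpholine, THF, −15 °C; then NaBH4, H2O, 0 °C
Reagents that add atoms: none
Why: Borohydride reduction of the mixed carbonic anhydride is fast at 0 °C and should spare both the δ-lactone and the terminal alkyne, which borane would hydroborate.

Step 10
Reactants: 16 (4R,6R)-6-[(2R)-but-3-yn-2-yl]-4-(2-hydroxyethyl)oxan-2-one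
Product: 17 2-[(2R,4S)-2-[(2R)-but-3-yn-2-yl]-6-oxooxan-4-yl]acetaldehyde
Conditions: Dess–Martin periodinane, NaHCO3, CH2Cl2, 0 °C to rt
Reagents that add atoms: none
Why: Dess–Martin oxidation of the primary alcohol, run at once on crude 16 so that the hydroxy lactone has no time to translactonise onto the primary hydroxyl.

Step 11
Reactants: 18 2-(diethoxyphosphoryl)acetic acid; 19 2-(trimethylsilyl)ethan-1-ol
Product: 20 2-(trimethylsilyl)ethyl 2-(diethoxyphosphoryl)acetate
Conditions: DCC, DMAP (cat.), CH2Cl2, 0 °C to rt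
Reagents that add atoms: none
Why: Steglich esterification gives the phosphonate reagent carrying a fluoride-labile ester.

Step 12
Reactants: 17 2-[(2R,4S)-2-[(2R)-but-3-yn-2-yl]-6-oxooxan-4-yl]acetaldehyde; 20 2-(trimethylsilyl)ethyl 2-(diethoxyphosphoryl)acetate
Product: 21 2-(trimethylsilyl)ethyl (2E)-4-[(2R,4R)-2-[(2R)-but-3-yn-2-yl]-6-oxooxan-4-yl]but-2-enoate
Conditions: LiCl, DBU, MeCN, 0 °C to rt
Reagents that add atoms: none
Why: Masamune–Roush variant of the Horner–Wadsworth–Emmons olefination, whose amine base is mild enough for the enolisable aldehyde and the lactone and whose stabilised phosphonate gives the E enoate.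

Step 13
Reactants: 21 2-(trimethylsilyl)ethyl (2E)-4-[(2R,4R)-2-[(2R)-but-3-yn-2-yl]-6-oxooxan-4-yl]but-2-enoate
Product: 23 2-(trimethylsilyl)ethyl (2E)-4-[(2R,4R)-2-[(2R,3E)-4-iodobut-3-en-2-yl]-6-oxooxan-4-yl]but-2-enoate, via alkenylzirconocene 22 (not isolated)
Conditions: Cp2Zr(H)Cl, THF, rt; then I2, 0 °C
Reagents that add atoms: iodine II
Why: Hydrozirconation of a terminal alkyne is syn and places zirconium on the terminal carbon, and iodinolysis with retention gives the E vinyl iodide.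

Step 14
Reactants: 23 2-(trimethylsilyl)ethyl (2E)-4-[(2R,4R)-2-[(2R,3E)-4-iodobut-3-en-2-yl]-6-oxooxan-4-yl]but-2-enoate; 24 propyne
Product: 25 2-(trimethylsilyl)ethyl (2E)-4-[(2R,4R)-2-[(2R,3E)-hept-3-en-5-yn-2-yl]-6-oxooxan-4-yl]but-2-enoate
Conditions: PdCl2(PPh3)2 (cat.), CuI (cat.), Et3N, THF, rt
Reagents that add atoms: none
Why: Sonogashira coupling of the vinyl iodide with propyne keeps the alkene geometry and gives the methyl-capped 1,3-enyne at room temperature.

Step 15
Reactants: 26 prop-2-yn-1-ol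
Product: 28 (2E)-3-iodo-2-methylprop-2-en-1-ol, via alkenylalane 27 (not isolated)
Conditions: AlMe3, Cp2ZrCl2 (cat.), CH2Cl2, 0 °C to rt; then I2, THF, −30 °C
Reagents that add atoms: trimethylaluminium C[Al](C)C; iodine II
Why: Zirconium-catalysed Negishi carboalumination adds methyl and aluminium syn across the alkyne with aluminium on the terminal carbon, and iodinolysis gives the E iodide.

Step 16
Reactants: 28 (2E)-3-iodo-2-methylprop-2-en-1-ol
Product: 29 (2E)-3-iodo-2-methylprop-2-enal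
Conditions: MnO2, CH2Cl2, rt
Reagents that add atoms: none
Why: Allylic oxidation with MnO2 gives the enal without isomerising the iodoalkene.

Step 17
Reactants: 29 (2E)-3-iodo-2-methylprop-2-enal; 30 (4R)-4-benzyl-3-propanoyl-1,3-oxazolidin-2-one
Product: 32 (4R)-4-benzyl-3-[(2R,3R,4E)-3-hydroxy-5-iodo-2,4-dimethylpent-4-enoyl]-1,3-oxazolidin-2-one, via Z-boron enolate 31 (not isolated)
Conditions: Bu2BOTf, Et3N, CH2Cl2, 0 °C; then 29, −78 to 0 °C; H2O2, MeOH, pH 7 buffer
Reagents that add atoms: none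
Why: Evans syn aldol with the (R)-benzyl imide, in which the Z boron enolate adds to the enal through the Zimmerman–Traxler chair and sets C8 and C7 (2R,3R in the adduct).

Step 18
Reactants: 32 (4R)-4-benzyl-3-[(2R,3R,4E)-3-hydroxy-5-iodo-2,4-dimethylpent-4-enoyl]-1,3-oxazolidin-2-one
Product: 33 (2R,3R,4E)-3-hydroxy-5-iodo-N-methoxy-N,2,4-trimethylpent-4-enamide
Conditions: MeNH(OMe)·HCl, AlMe3, CH2Cl2, −10 °C to rt; aq. potassium sodium tartrate
Reagents that add atoms: N,O-dimethylhydroxylamine hydrochloride CNOC.Cl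
Why: Weinreb transamination removes the auxiliary and installs an acyl donor that accepts only one equivalent of a carbon nucleophile.

Step 19
Reactants: 33 (2R,3R,4E)-3-hydroxy-5-iodo-N-methoxy-N,2,4-trimethylpent-4-enamide; 34 ethyl acetate
Product: 36 ethyl (4R,5R,6E)-5-hydroxy-7-iodo-4,6-dimethyl-3-oxohept-6-enoate, via lithium enolate 35 (not isolated)
Conditions: 34, LiN(i-Pr)2 (excess), THF, −78 °C; then 33, −78 to −40 °C
Reagents that add atoms: none
Why: Crossed Claisen-type acylation, in which excess ester enolate adds to the Weinreb amide and the chelated adduct collapses only on work-up, so the δ-hydroxy β-keto ester forms without double addition.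

Step 20
Reactants: 36 ethyl (4R,5R,6E)-5-hydroxy-7-iodo-4,6-dimethyl-3-oxohept-6-enoate
Product: 37 ethyl (3S,4S,5R,6E)-3,5-dihydroxy-7-iodo-4,6-dimethylhept-6-enoate
Conditions: Me4NBH(OAc)3, MeCN–AcOH, −30 °C
Reagents that add atoms: none
Why: Evans–Saksena reduction, in which the C7 alkoxy(diacetoxy)borohydride delivers hydride intramolecularly through a chair to give the 1,3-anti diol and so sets C9 (S) irrespective of the C8 methyl.

Step 21
Reactants: 37 ethyl (3S,4S,5R,6E)-3,5-dihydroxy-7-iodo-4,6-dimethylhept-6-enoate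
Product: 38 ethyl (3S,4S,5R,6E)-7-iodo-4,6-dimethyl-3,5-bis(triethylsilyloxy)hept-6-enoate
Conditions: Et3SiOTf, 2,6-lutidine, CH2Cl2, −78 to 0 °C
Reagents that add atoms: triethylsilyl triflate CC[Si](CC)(CC)OS(=O)(=O)C(F)(F)F
Why: Silylation of both secondary hydroxyls with a silyl triflate and a hindered base, chosen so that fluoride removes them together with the ester group in the last step.

Step 22
Reactants: 39 2-methyl-1,3-oxazole-4-carbaldehyde; 40 2-(triphenylphosphoranylidene)propanal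
Product: 41 (2E)-2-methyl-3-(2-methyl-1,3-oxazol-4-yl)prop-2-enal
Conditions: PhMe, 80 °C
Reagents that add atoms: none
Why: Wittig olefination with a stabilised α-methyl ylide gives the E trisubstituted enal (C1=C2).

Step 23
Reactants: 41 (2E)-2-methyl-3-(2-methyl-1,3-oxazol-4-yl)prop-2-enal; 42 2-(dichloromethyl)-4,4,5,5-tetramethyl-1,3,2-dioxaborolane
Product: 43 2-methyl-4-[(1E,3E)-2-methyl-4-(4,4,5,5-tetramethyl-1,3,2-dioxaborolan-2-yl)buta-1,3-dien-1-yl]-1,3-oxazole
Conditions: CrCl2, LiI, THF, rt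
Reagents that add atoms: none
Why: Takai–Utimoto olefination, in which the geminal dichromium species from the dihalomethylboronate adds to the aldehyde and eliminates to give the E alkenylboronate (C3=C4).

Step 24
Reactants: 38 ethyl (3S,4S,5R,6E)-7-iodo-4,6-dimethyl-3,5-bis(triethylsilyloxy)hept-6-enoate; 43 2-methyl-4-[(1E,3E)-2-methyl-4-(4,4,5,5-tetramethyl-1,3,2-dioxaborolan-2-yl)buta-1,3-dien-1-yl]-1,3-oxazole
Product: 44 ethyl (3S,4S,5R,6E,8E,10E)-4,6,10-trimethyl-11-(2-methyl-1,3-oxazol-4-yl)-3,5-bis(triethylsilyloxy)undeca-6,8,10-trienoate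
Conditions: Pd(dppf)Cl2 (cat.), AsPh3, Cs2CO3, DMF–H2O, rt
Reagents that add atoms: none
Why: Suzuki–Miyaura coupling of the alkenyl iodide with the dienylboronate forms C4–C5 with retention of both alkene geometries.

Step 25
Reactants: 44 ethyl (3S,4S,5R,6E,8E,10E)-4,6,10-trimethyl-11-(2-methyl-1,3-oxazol-4-yl)-3,5-bis(triethylsilyloxy)undeca-6,8,10-trienoate
Product: 45 (3S,4S,5R,6E,8E,10E)-4,6,10-trimethyl-11-(2-methyl-1,3-oxazol-4-yl)-3,5-bis(triethylsilyloxy)undeca-6,8,10-trienal
Conditions: i-Bu2AlH, CH2Cl2, −78 °C; aq. potassium sodium tartrate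
Reagents that add atoms: none
Why: Partial ester reduction at −78 °C, helped by the β-silyloxy group that stabilises the aluminium hemiacetal, gives the C11 aldehyde.

Step 26
Reactants: 25 2-(trimethylsilyl)ethyl (2E)-4-[(2R,4R)-2-[(2R,3E)-hept-3-en-5-yn-2-yl]-6-oxooxan-4-yl]but-2-enoate; 45 (3S,4S,5R,6E,8E,10E)-4,6,10-trimethyl-11-(2-methyl-1,3-oxazol-4-yl)-3,5-bis(triethylsilyloxy)undeca-6,8,10-trienal
Product: 46 C11-epimeric dienol: 2-(trimethylsilyl)ethyl ester and 7,9-bis(triethylsilyl) ether of the target acid with either configuration at C11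
Conditions: Ni(cod)2 (cat.), tricyclopentylphosphine (cat.), Et3B, EtOAc, rt
Reagents that add atoms: none
Why: Nickel-catalysed reductive coupling of a 1,3-enyne with an aldehyde, in which oxidative cyclisation directed by the conjugated alkene forms C11–C12 at the methyl-bearing alkyne carbon and syn delivery of hydrogen from Et3B to C13 gives the E trisubstituted alkene, while no control at C11 is asked of this step.

Step 27
Reactants: 46 C11-epimeric dienol
Product: 47 C11 ketone: 2-(trimethylsilyl)ethyl ester and 7,9-bis(triethylsilyl) ether of the 11-oxo analogue of the target acid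
Conditions: Dess–Martin periodinane, NaHCO3, CH2Cl2, 0 °C
Reagents that add atoms: none
Why: Dess–Martin oxidation of the only free hydroxyl converges both C11 epimers to the dienone.

Step 28
Reactants: 47 C11 ketone
Product: 48 (11R)-alcohol: 2-(trimethylsilyl)ethyl ester and 7,9-bis(triethylsilyl) ether of the target acid
Conditions: (S)-2-methyl-CBS-oxazaborolidine, catecholborane, PhMe, −78 °C
Reagents that add atoms: none
Why: Corey–Bakshi–Shibata reduction, in which the α-methyl dienyl group acts as the large substituent so that the (S)-oxazaborolidine should deliver hydride to give the 11R alcohol, and catecholborane at −78 °C leaves lactone, enoate and polyene untouched.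

Step 29
Reactants: 48 (11R)-alcohol
Product: 49 (2E)-4-[(2R,4R)-2-[(2R,3E,5E,7R,9S,10S,11R,12E,14E,16E)-7,9,11-trihydroxy-6,10,12,16-tetramethyl-17-(2-methyl-1,3-oxazol-4-yl)heptadeca-3,5,12,14,16-pentaen-2-yl]-6-oxooxan-4-yl]but-2-enoic acid
Conditions: TBAF, THF, 0 °C to rt; AcOH
Reagents that add atoms: none
Why: Fluoride-mediated global deprotection cleaves both triethylsilyl ethers and fragments the 2-(trimethylsilyl)ethyl ester by β-elimination in one operation that should spare the δ-lactone and the acid-sensitive allylic alcohols.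

**Compound list**
1 | 2-(cyclopent-3-en-1-yl)acetic acid | OC(=O)CC1CC=CC1 | starting material
2 | 2-(cyclopent-3-en-1-yl)ethan-1-ol | OCCC1CC=CC1 | intermediate
3 | 2-(cyclopent-3-en-1-yl)acetaldehyde | O=CCC1CC=CC1 | intermediate
4 | (4S)-4-benzyl-3-propanoyl-1,3-oxazolidin-2-one | CCC(=O)N1[C@@H](Cc2ccccc2)COC1=O | starting material
5 | Z dibutylboron enolate of 4 | C/C=C(\OB(CCCC)CCCC)N1[C@@H](Cc2ccccc2)COC1=O | intermediate
6 | (4S)-4-benzyl-3-[(2S,3R)-4-(cyclopent-3-en-1-yl)-3-hydroxy-2-methylbutanoyl]-1,3-oxazolidin-2-one | O=C([C@@H](C)[C@H](O)CC1CC=CC1)N1[C@@H](Cc2ccccc2)COC1=O | intermediate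
7 | (2S,3R)-4-(cyclopent-3-en-1-yl)-3-hydroxy-N-methoxy-N,2-dimethylbutanamide | CON(C)C(=O)[C@@H](C)[C@H](O)CC1CC=CC1 | intermediate
8 | (2S,3R)-4-(cyclopent-3-en-1-yl)-N-methoxy-N,2-dimethyl-3-(triethylsilyloxy)butanamide | CON(C)C(=O)[C@@H](C)[C@H](O[Si](CC)(CC)CC)CC1CC=CC1 | intermediate
9 | (2S,3R)-4-(cyclopent-3-en-1-yl)-2-methyl-3-(triethylsilyloxy)butanal | O=C[C@@H](C)[C@H](O[Si](CC)(CC)CC)CC1CC=CC1 | intermediate
10 | {[(2R,3R)-1-(cyclopent-3-en-1-yl)-3-methylpent-4-yn-2-yl]oxy}triethylsilane (key-step precursor) | C#C[C@@H](C)[C@H](O[Si](CC)(CC)CC)CC1CC=CC1 | intermediate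
11 | 3-[(2R,3R)-3-methyl-2-(triethylsilyloxy)pent-4-yn-1-yl]pentanedial | C#C[C@@H](C)[C@H](O[Si](CC)(CC)CC)CC(CC=O)CC=O | intermediate
12 | 3-[(2R,3R)-3-methyl-2-(triethylsilyloxy)pent-4-yn-1-yl]pentanedioic acid | C#C[C@@H](C)[C@H](O[Si](CC)(CC)CC)CC(CC(=O)O)CC(=O)O | intermediate
13 | 3-[(2R,3R)-2-hydroxy-3-methylpent-4-yn-1-yl]pentanedioic acid | C#C[C@@H](C)[C@H](O)CC(CC(=O)O)CC(=O)O | intermediate
14 | 2-[(2R,4S)-2-[(2R)-but-3-yn-2-yl]-6-oxooxan-4-yl]acetic acid (cis-4,6 lactone, key-step product) | C#C[C@@H](C)[C@H]1C[C@@H](CC(=O)O)CC(=O)O1 | intermediate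
15 | mixed isobutyl carbonic anhydride of 14 | C#C[C@@H](C)[C@H]1C[C@@H](CC(=O)OC(=O)OCC(C)C)CC(=O)O1 | intermediate
16 | (4R,6R)-6-[(2R)-but-3-yn-2-yl]-4-(2-hydroxyethyl)oxan-2-one | C#C[C@@H](C)[C@H]1C[C@@H](CCO)CC(=O)O1 | intermediate
17 | 2-[(2R,4S)-2-[(2R)-but-3-yn-2-yl]-6-oxooxan-4-yl]acetaldehyde | C#C[C@@H](C)[C@H]1C[C@@H](CC=O)CC(=O)O1 | intermediate
18 | 2-(diethoxyphosphoryl)acetic acid | OC(=O)CP(=O)(OCC)OCC | starting material
19 | 2-(trimethylsilyl)ethan-1-ol | OCC[Si](C)(C)C | starting material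
20 | 2-(trimethylsilyl)ethyl 2-(diethoxyphosphoryl)acetate | CCOP(=O)(CC(=O)OCC[Si](C)(C)C)OCC | intermediate
21 | 2-(trimethylsilyl)ethyl (2E)-4-[(2R,4R)-2-[(2R)-but-3-yn-2-yl]-6-oxooxan-4-yl]but-2-enoate | C#C[C@@H](C)[C@H]1C[C@@H](C/C=C/C(=O)OCC[Si](C)(C)C)CC(=O)O1 | intermediate
22 | (E)-alkenyl(chloro)zirconocene from 21 (Zr on C14) | Cl[Zr](/C=C/[C@@H](C)[C@H]1C[C@@H](C/C=C/C(=O)OCC[Si](C)(C)C)CC(=O)O1)(C1C=CC=C1)C1C=CC=C1 | intermediate
23 | 2-(trimethylsilyl)ethyl (2E)-4-[(2R,4R)-2-[(2R,3E)-4-iodobut-3-en-2-yl]-6-oxooxan-4-yl]but-2-enoate | I/C=C/[C@@H](C)[C@H]1C[C@@H](C/C=C/C(=O)OCC[Si](C)(C)C)CC(=O)O1 | intermediate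
24 | propyne | CC#C | starting material
25 | 2-(trimethylsilyl)ethyl (2E)-4-[(2R,4R)-2-[(2R,3E)-hept-3-en-5-yn-2-yl]-6-oxooxan-4-yl]but-2-enoate | CC#C/C=C/[C@@H](C)[C@H]1C[C@@H](C/C=C/C(=O)OCC[Si](C)(C)C)CC(=O)O1 | intermediate
26 | prop-2-yn-1-ol | C#CCO | starting material
27 | (E)-alkenylalane from 26 (dimethylaluminium alkoxide, AlMe2 on C3) | C[Al](C)OC/C(C)=C/[Al](C)C | intermediate
28 | (2E)-3-iodo-2-methylprop-2-en-1-ol | OC/C(C)=C/I | intermediate
29 | (2E)-3-iodo-2-methylprop-2-enal | O=C/C(C)=C/I | intermediate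
30 | (4R)-4-benzyl-3-propanoyl-1,3-oxazolidin-2-one | CCC(=O)N1[C@H](Cc2ccccc2)COC1=O | starting material
31 | Z dibutylboron enolate of 30 | C/C=C(\OB(CCCC)CCCC)N1[C@H](Cc2ccccc2)COC1=O | intermediate
32 | (4R)-4-benzyl-3-[(2R,3R,4E)-3-hydroxy-5-iodo-2,4-dimethylpent-4-enoyl]-1,3-oxazolidin-2-one | I/C=C(\C)[C@H](O)[C@@H](C)C(=O)N1[C@H](Cc2ccccc2)COC1=O | intermediate
33 | (2R,3R,4E)-3-hydroxy-5-iodo-N-methoxy-N,2,4-trimethylpent-4-enamide | I/C=C(\C)[C@H](O)[C@@H](C)C(=O)N(C)OC | intermediate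
34 | ethyl acetate | CCOC(C)=O | starting material
35 | lithium enolate of ethyl acetate | [Li+].[O-]C(=C)OCC | intermediate
36 | ethyl (4R,5R,6E)-5-hydroxy-7-iodo-4,6-dimethyl-3-oxohept-6-enoate | I/C=C(\C)[C@H](O)[C@@H](C)C(=O)CC(=O)OCC | intermediate
37 | ethyl (3S,4S,5R,6E)-3,5-dihydroxy-7-iodo-4,6-dimethylhept-6-enoate | I/C=C(\C)[C@H](O)[C@@H](C)[C@@H](O)CC(=O)OCC | intermediate
38 | ethyl (3S,4S,5R,6E)-7-iodo-4,6-dimethyl-3,5-bis(triethylsilyloxy)hept-6-enoate | I/C=C(\C)[C@H](O[Si](CC)(CC)CC)[C@@H](C)[C@@H](O[Si](CC)(CC)CC)CC(=O)OCC | intermediate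
39 | 2-methyl-1,3-oxazole-4-carbaldehyde | Cc1nc(C=O)co1 | starting material
40 | 2-(triphenylphosphoranylidene)propanal | CC(C=O)=P(c1ccccc1)(c1ccccc1)c1ccccc1 | starting material
41 | (2E)-2-methyl-3-(2-methyl-1,3-oxazol-4-yl)prop-2-enal | O=C/C(C)=C/c1coc(C)n1 | intermediate
42 | 2-(dichloromethyl)-4,4,5,5-tetramethyl-1,3,2-dioxaborolane | ClC(Cl)B1OC(C)(C)C(C)(C)O1 | starting material
43 | 2-methyl-4-[(1E,3E)-2-methyl-4-(4,4,5,5-tetramethyl-1,3,2-dioxaborolan-2-yl)buta-1,3-dien-1-yl]-1,3-oxazole | CC(/C=C/B1OC(C)(C)C(C)(C)O1)=C\c1coc(C)n1 | intermediate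
44 | ethyl (3S,4S,5R,6E,8E,10E)-4,6,10-trimethyl-11-(2-methyl-1,3-oxazol-4-yl)-3,5-bis(triethylsilyloxy)undeca-6,8,10-trienoate | CC(/C=C/C=C(\C)[C@H](O[Si](CC)(CC)CC)[C@@H](C)[C@@H](O[Si](CC)(CC)CC)CC(=O)OCC)=C\c1coc(C)n1 | intermediate
45 | (3S,4S,5R,6E,8E,10E)-4,6,10-trimethyl-11-(2-methyl-1,3-oxazol-4-yl)-3,5-bis(triethylsilyloxy)undeca-6,8,10-trienal (C1–C11 aldehyde) | CC(/C=C/C=C(\C)[C@H](O[Si](CC)(CC)CC)[C@@H](C)[C@@H](O[Si](CC)(CC)CC)CC=O)=C\c1coc(C)n1 | intermediate
46 | C11-epimeric dienol: 2-(trimethylsilyl)ethyl ester and 7,9-bis(triethylsilyl) ether of the target acid, C11 unassigned | CC(/C=C/C=C(\C)[C@H](O[Si](CC)(CC)CC)[C@@H](C)[C@@H](O[Si](CC)(CC)CC)CC(O)/C(C)=C/C=C/[C@@H](C)[C@H]1C[C@@H](C/C=C/C(=O)OCC[Si](C)(C)C)CC(=O)O1)=C\c1coc(C)n1 | intermediate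
47 | C11 ketone: 2-(trimethylsilyl)ethyl ester and 7,9-bis(triethylsilyl) ether of the 11-oxo analogue of the target acid | CC(/C=C/C=C(\C)[C@H](O[Si](CC)(CC)CC)[C@@H](C)[C@@H](O[Si](CC)(CC)CC)CC(=O)/C(C)=C/C=C/[C@@H](C)[C@H]1C[C@@H](C/C=C/C(=O)OCC[Si](C)(C)C)CC(=O)O1)=C\c1coc(C)n1 | intermediate
48 | (11R)-alcohol: 2-(trimethylsilyl)ethyl ester and 7,9-bis(triethylsilyl) ether of the target acid | CC(/C=C/C=C(\C)[C@H](O[Si](CC)(CC)CC)[C@@H](C)[C@@H](O[Si](CC)(CC)CC)C[C@@H](O)/C(C)=C/C=C/[C@@H](C)[C@H]1C[C@@H](C/C=C/C(=O)OCC[Si](C)(C)C)CC(=O)O1)=C\c1coc(C)n1 | intermediate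
49 | (2E)-4-[(2R,4R)-2-[(2R,3E,5E,7R,9S,10S,11R,12E,14E,16E)-7,9,11-trihydroxy-6,10,12,16-tetramethyl-17-(2-methyl-1,3-oxazol-4-yl)heptadeca-3,5,12,14,16-pentaen-2-yl]-6-oxooxan-4-yl]but-2-enoic acid (CNP0198746.1) | CC(/C=C/C=C(\C)[C@H](O)[C@@H](C)[C@@H](O)C[C@@H](O)/C(C)=C/C=C/[C@@H](C)[C@H]1C[C@@H](C/C=C/C(=O)O)CC(=O)O1)=C\c1coc(C)n1 | target

**Step count and risks**

Total step count: 29. Longest linear sequence: 17 steps (steps 1–10, 12–14, 26–29).

Steps most likely to fail:

Step 8. The equilibrium between the two arm-isomeric lactones may not lie far enough on the cis side, or equilibration may be slow, so that material is lost in recycling. The fallback replaces thermodynamic arm selection by reagent-controlled desymmetrisation. It sets out from silyloxy diacid 12, isolated by stopping step 8 after the chlorite stage. Ac2O at 50 °C would close 12 to the glutaric anhydride 4-[(2R,3R)-3-methyl-2-(triethylsilyloxy)pent-4-yn-1-yl]oxane-2,6-dione F1. Alkaloid-catalysed methanolysis (MeOH, Et2O, −20 °C, with (DHQD)2AQN or its pseudoenantiomer (DHQ)2AQN, whichever opens the carbonyl destined to be C21, to be identified on a test scale) would give the hemiester (3S)-5-methoxy-3-[(2R,3R)-3-methyl-2-(triethylsilyloxy)pent-4-yn-1-yl]-5-oxopentanoic acid F2. TBAF in THF would then remove the silyl group to give, as its carboxylate, (3S)-3-[(2R,3R)-2-hydroxy-3-methylpent-4-yn-1-yl]-5-methoxy-5-oxopentanoic acid F3; its C17 alkoxide can attack only the methyl ester arm because the other arm is a carboxylate, and acidic work-up would return lactone acid 14, where the route is rejoined.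

Step 26. Zerovalent nickel may be diverted by the triene of 45 (diene–aldehyde coupling) or held by the enoate of 25, or the oxidative cyclisation may lose regiocontrol. The fallback is a chromium-mediated alkenylation that sets out from enyne 25. Cp2Zr(H)Cl (THF, rt) should add across the internal alkyne with zirconium on the less hindered, methyl-bearing carbon C12 to give the dienyl(chloro)zirconocene F4. Iodinolysis (I2, 0 °C) would give 2-(trimethylsilyl)ethyl (2E)-4-[(2R,4R)-2-[(2R,3E,5E)-6-iodohepta-3,5-dien-2-yl]-6-oxooxan-4-yl]but-2-enoate F5. Nozaki–Hiyama–Kishi coupling of this iodide with aldehyde 45 (CrCl2, NiCl2 cat., DMSO, rt) would give dienol 46 as its C11 epimers, where the route is rejoined before step 27.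

Step 28. Hydride delivery to the dienone may show poor facial selectivity, because the β-silyloxy group and the remote Lewis-basic sites can perturb the oxazaborolidine complex, or conjugate reduction may compete. The fallback is a substrate-directed reduction that sets out from ketone 47. HF·pyridine buffered with pyridine (THF, 0 °C) would remove both triethylsilyl groups to give the 2-(trimethylsilyl)ethyl ester of the 7,9-dihydroxy-11-oxo analogue of the target F6. Narasaka–Prasad reduction (Et2BOMe, NaBH4, THF–MeOH, −78 °C), in which the C9 borinate chelates the C11 ketone and hydride attacks the chelate from outside, should give the 9,11-syn diol, that is the 2-(trimethylsilyl)ethyl ester of the target F7. TBAF (THF, 0 °C to rt) would then cleave the ester, and the route is rejoined at target 49.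

**Further compounds**
F1 | step 8 | 4-[(2R,3R)-3-methyl-2-(triethylsilyloxy)pent-4-yn-1-yl]oxane-2,6-dione | C#C[C@@H](C)[C@H](O[Si](CC)(CC)CC)CC1CC(=O)OC(=O)C1
F2 | step 8 | (3S)-5-methoxy-3-[(2R,3R)-3-methyl-2-(triethylsilyloxy)pent-4-yn-1-yl]-5-oxopentanoic acid | C#C[C@@H](C)[C@H](O[Si](CC)(CC)CC)C[C@@H](CC(=O)O)CC(=O)OC
F3 | step 8 | (3S)-3-[(2R,3R)-2-hydroxy-3-methylpent-4-yn-1-yl]-5-methoxy-5-oxopentanoic acid | C#C[C@@H](C)[C@H](O)C[C@@H](CC(=O)O)CC(=O)OC
F4 | step 26 | (3E,5E)-dienyl(chloro)zirconocene from 25 (Zr on C12) | Cl[Zr](/C(C)=C/C=C/[C@@H](C)[C@H]1C[C@@H](C/C=C/C(=O)OCC[Si](C)(C)C)CC(=O)O1)(C1C=CC=C1)C1C=CC=C1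
F5 | step 26 | 2-(trimethylsilyl)ethyl (2E)-4-[(2R,4R)-2-[(2R,3E,5E)-6-iodohepta-3,5-dien-2-yl]-6-oxooxan-4-yl]but-2-enoate | I/C(C)=C/C=C/[C@@H](C)[C@H]1C[C@@H](C/C=C/C(=O)OCC[Si](C)(C)C)CC(=O)O1
F6 | step 28 | 2-(trimethylsilyl)ethyl ester of the 7,9-dihydroxy-11-oxo analogue of the target | CC(/C=C/C=C(\C)[C@H](O)[C@@H](C)[C@@H](O)CC(=O)/C(C)=C/C=C/[C@@H](C)[C@H]1C[C@@H](C/C=C/C(=O)OCC[Si](C)(C)C)CC(=O)O1)=C\c1coc(C)n1
F7 | step 28 | 2-(trimethylsilyl)ethyl ester of the target | CC(/C=C/C=C(\C)[C@H](O)[C@@H](C)[C@@H](O)C[C@@H](O)/C(C)=C/C=C/[C@@H](C)[C@H]1C[C@@H](C/C=C/C(=O)OCC[Si](C)(C)C)CC(=O)O1)=C\c1coc(C)n1
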